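**Retrosynthetic overview**

1. Labdane numbering is used: ring A = C1–C5 and C10, ring B = C5–C10, side chain C11–C16 on C9, C17 on C8, C18/C19 on C4, C20 on C10. The (E)-C13(C16)=C14–C15H2OH unit is traced to a terminal alkyne (methylalumination, then formaldehyde). The C8 carbinol is traced to a C8 ketone via the exocyclic alkene, its α-epoxide and hydride.
2. Ring B with the C8 ketone is made by one-carbon expansion of the cyclopentanone ring C5–C6–C7–C8–C10 of a trans-fused bromo-hydrindanone. A β-oxido carbenoid, built at C8 from a 1,1-dibromide that carries C9 and C11–C14, inserts C9 into the C8–C10 bond. This joins both fragments and forms C8–C9 and C9–C10 in one flask.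
3. Enabling feature: C8 is a carbonyl carbon whose neighbour C10 is fully substituted (C1, C5, C20), so the electron-rich C8–C10 bond is the one expected to migrate to the carbenoid carbon. The carbonyl re-formed at C8 sits where the tertiary alcohol is needed and makes C9–H epimerizable, so the side chain settles equatorial.
4. The hydrindanone comes by ozonolysis of an exocyclic allene. The allene comes from an enantioselective bromonium-initiated bicyclization of an acyclic dienyne propargylsilane (one flask from (E)-geranylacetone), which sets C3–Br, C5 and C10 together.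
5. Order of ring formation: ring A and the cyclopentane together (bromocyclization), then ring B by expansion of the cyclopentane; the side-chain alkene is made last.

Key step: step 6

Remark: the SMILES is read as the (3R,5S,8S,9S,10R) bromolabdane (mirror-image ring system relative to common labdanes); "α" means the face opposite the C20 methyl; the antipode of the step 2 catalyst that gives this series must be fixed in a first run, and the (S) form is written.

**Route**

Step 1
Reactants: 1 (E)-geranylacetone [(5E)-6,10-dimethylundeca-5,9-dien-2-one]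
Product: 4 trimethyl[(6E)-7,11-dimethyldodeca-6,10-dien-2-yn-1-yl]silane, via enol phosphate 2 (not isolated), via lithium acetylide 3 (not isolated)
Conditions: LiN(iPr)2 (1.05 equiv), THF, −78 °C; ClP(O)(OEt)2, −78 °C → rt; LiN(iPr)2 (2.2 equiv), −78 °C → rt; Me3SiCH2OTf (1.5 equiv), −78 °C → rt
Reagents that add atoms: (trimethylsilyl)methyl trifluoromethanesulfonate, C[Si](C)(C)COS(=O)(=O)C(F)(F)F
Why: Kinetic deprotonation at the methyl group, O-phosphorylation and double elimination (methyl ketone to alkyne by the enol phosphate method) should deliver the lithium acetylide in the flask, which is alkylated directly by SN2 attack on the primary α-silyl triflate (the hindered diisopropylamine and the phosphate salt being poor nucleophiles toward this neopentyl-type electrophile) to give the propargylsilane that will terminate the cyclization, the remote trisubstituted alkenes and their (E) geometry staying untouched; no stereocenter is formed.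

Step 2
Reactants: 4 trimethyl[(6E)-7,11-dimethyldodeca-6,10-dien-2-yn-1-yl]silane
Product: 5 (3aS,5R,7aR)-5-bromo-1-ethenylidene-4,4,7a-trimethyloctahydro-1H-indene (trans-fused; Br equatorial, cis to the angular methyl)
Conditions: 1,3-dibromo-5,5-dimethylhydantoin (1.0 equiv), (S)-3,3′-bis(2,4,6-triisopropylphenyl)-1,1′-binaphthyl-2,2′-diyl N-triflylthiophosphoramide (10 mol %), toluene/CH2Cl2, −78 °C
Reagents that add atoms: 1,3-dibromo-5,5-dimethylhydantoin, CC1(C)N(Br)C(=O)N(Br)C1=O
Why: The chiral sulfur Lewis base should pass Br+ to the terminal, least hindered alkene with face selection (Lewis-base-catalysed enantioselective bromonium polyene cyclization), the chair-like anti addition across the (E)-C5=C10 alkene then relays this to equatorial C3–Br and trans C5–H/C10–CH3, and the C10 cation is captured 5-exo by alkyne carbon C8 because only that mode places the vinyl cation β to silicon (propargylsilane-terminated cation–olefin cyclization), loss of the silyl group giving the allene.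

Step 3
Reactants: 5 (3aS,5R,7aR)-5-bromo-1-ethenylidene-4,4,7a-trimethyloctahydro-1H-indene
Product: 6 (3aS,5R,7aR)-5-bromo-4,4,7a-trimethyloctahydro-1H-inden-1-one
Conditions: O3, CH2Cl2, −78 °C; Me2S, −78 °C → rt
Reagents that add atoms: ozone, [O-][O+]=O
Why: Ozonolysis should cleave the electron-rich exocyclic allene at the ring C=C bond to leave the cyclopentanone, the bromide is inert, and no stereocenter can epimerize because C10 next to the new ketone is quaternary.

Step 4
Reactants: 7 5-(trimethylsilyl)pent-4-yn-1-ol
Product: 8 5-(trimethylsilyl)pent-4-ynal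
Conditions: PhI(OAc)2, 2,2,6,6-tetramethylpiperidin-1-oxyl (10 mol %), CH2Cl2, rt
Reagents that add atoms: none
Why: Oxoammonium-mediated oxidation of the primary alcohol should stop at the aldehyde and tolerates the silyl alkyne; no stereocenter is formed.

Step 5
Reactants: 8 5-(trimethylsilyl)pent-4-ynal
Product: 9 (5,5-dibromopent-1-yn-1-yl)trimethylsilane
Conditions: P(OPh)3, Br2, CH2Cl2, −60 °C → rt
Reagents that add atoms: bromine, BrBr
Why: Deoxygenative geminal dibromination of the aldehyde by the preformed phosphite–bromine adduct (oxygen leaves as triphenyl phosphate) should give the 1,1-dibromide without bromination of the silyl alkyne at low temperature; no stereocenter is formed.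

Step 6
Reactants: 6 (3aS,5R,7aR)-5-bromo-4,4,7a-trimethyloctahydro-1H-inden-1-one; 9 (5,5-dibromopent-1-yn-1-yl)trimethylsilane
Product: 14 (1S,4aS,6R,8aR)-6-bromo-5,5,8a-trimethyl-1-[4-(trimethylsilyl)but-3-yn-1-yl]octahydronaphthalen-2(1H)-one, via dibromoalkyllithium 10 (not isolated), via dibromo alkoxide 11 (not isolated), via β-oxido carbenoid 12 (not isolated), via lithium enolate 13 (not isolated)
Conditions: 9 (1.5 equiv), lithium 2,2,6,6-tetramethylpiperidide, THF/Et2O, −105 °C; 6, −105 → −90 °C; nBuLi, −95 → 0 °C; aq NH4Cl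
Reagents that add atoms: none
Why: The amide base deprotonates 9 to the α,α-dibromoalkyllithium 10, which adds to the C8 carbonyl of 6 to give alkoxide 11; bromine–lithium exchange with nBuLi then gives the β-oxido carbenoid 12, in which the C8–C10 σ-bond anti to the remaining C–Br bond migrates to the carbenoid carbon C9 as bromide leaves, giving enolate 13. The closest known reaction type is the β-oxido carbenoid one-carbon ring enlargement of cyclic ketones with 1,1-dibromoalkanes, which gives 2-alkyl homologated ketones through their regiodefined enolates. No ring is closed by cyclization: ring B (C5–C6–C7–C8–C9–C10) arises by 1,2-shift from the cyclopentanone ring (C5–C6–C7–C8–C10), C9 being inserted into the C8–C10 bond with retention at the migrating quaternary C10. The new stereocenter C9 is set on protonation of enolate 13 from the α-face, opposite the axial C20 methyl, which puts the side chain equatorial; this is also the thermodynamic epimer and is secured in step 7. The step needs migration of C10 rather than C7, which the higher migratory aptitude of the fully substituted carbon toward the electrophilic carbenoid centre should secure, and exchange at the geminal dibromide rather than at C3–Br, which the hindered, equatorial, non-geminal nature of that bromide at −95 °C should secure.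

Step 7
Reactants: 14 (1S,4aS,6R,8aR)-6-bromo-5,5,8a-trimethyl-1-[4-(trimethylsilyl)but-3-yn-1-yl]octahydronaphthalen-2(1H)-one
Product: 15 (1S,4aS,6R,8aR)-6-bromo-1-(but-3-yn-1-yl)-5,5,8a-trimethyloctahydronaphthalen-2(1H)-one
Conditions: K2CO3, MeOH, rt
Reagents that add atoms: none
Why: Methoxide-mediated protodesilylation frees the terminal alkyne while the base equilibrates C9, α to the C8 ketone, to the epimer with the equatorial side chain (C9–H on the α-face), which is the configuration of the target.

Step 8
Reactants: 15 (1S,4aS,6R,8aR)-6-bromo-1-(but-3-yn-1-yl)-5,5,8a-trimethyloctahydronaphthalen-2(1H)-one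
Product: 16 (1R,4aS,6R,8aS)-6-bromo-1-(but-3-yn-1-yl)-5,5,8a-trimethyl-2-methylidenedecahydronaphthalene
Conditions: Ph3PCH3Br, KN(SiMe3)2, THF, 0 → 60 °C
Reagents that add atoms: methyltriphenylphosphonium bromide, C[P+](c1ccccc1)(c1ccccc1)c1ccccc1.[Br-]
Why: Wittig methylenation with excess ylide should convert the hindered C8 ketone into the exocyclic C8=C17 alkene, C9 being already the thermodynamic epimer and the equatorial C3 bromide having no anti-periplanar hydrogen for E2.

Step 9
Reactants: 16 (1R,4aS,6R,8aS)-6-bromo-1-(but-3-yn-1-yl)-5,5,8a-trimethyl-2-methylidenedecahydronaphthalene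
Product: 17 (1S,2S,4aS,6R,8aR)-6-bromo-1-(but-3-yn-1-yl)-5,5,8a-trimethyloctahydro-1H-spiro[naphthalene-2,2′-oxirane] (epoxide oxygen α at C8)
Conditions: mCPBA, NaHCO3, CH2Cl2, 0 °C
Reagents that add atoms: 3-chloroperoxybenzoic acid, OOC(=O)c1cccc(Cl)c1
Why: Prilezhaev epoxidation should take place only at the 1,1-disubstituted alkene (the terminal alkyne is far less nucleophilic) and from the α-face, because the β-face of C8 is blocked by the syn-axial C20 methyl, which places the oxygen α at C8 as the target requires.

Step 10
Reactants: 17 (1S,2S,4aS,6R,8aR)-6-bromo-1-(but-3-yn-1-yl)-5,5,8a-trimethyloctahydro-1H-spiro[naphthalene-2,2′-oxirane]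
Product: 18 (1S,2S,4aS,6R,8aR)-6-bromo-1-(but-3-yn-1-yl)-2,5,5,8a-tetramethyldecahydronaphthalen-2-ol
Conditions: LiAlH4, THF, 0 °C → rt
Reagents that add atoms: none
Why: Hydride should open the spiro-epoxide by SN2 attack at the unhindered C17 methylene, so the C8–O bond keeps its α configuration and C17 becomes the axial methyl, while the hindered equatorial C3 bromide should react much more slowly.

Step 11
Reactants: 18 (1S,2S,4aS,6R,8aR)-6-bromo-1-(but-3-yn-1-yl)-2,5,5,8a-tetramethyldecahydronaphthalen-2-ol
Product: 21 (1S,2S,4aS,6R,8aR)-6-bromo-1-[(3E)-5-hydroxy-3-methylpent-3-en-1-yl]-2,5,5,8a-tetramethyldecahydronaphthalen-2-ol, via alkenylalane 19 (not isolated), via lithium alanate 20 (not isolated)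
Conditions: Me3Al (4 equiv), Cp2ZrCl2 (25 mol %), CH2Cl2, 0 °C → rt; nBuLi, THF, −78 °C; (CH2O)n, −78 °C → rt; aq potassium sodium tartrate
Reagents that add atoms: trimethylaluminium, C[Al](C)C; formaldehyde (as paraformaldehyde), C=O
Why: Negishi zirconium-catalysed carboalumination adds methyl and aluminium syn across the terminal alkyne with methyl at the internal carbon, and the derived alanate reacts with formaldehyde with retention of alkene geometry, which should give the (E)-C13=C14 allylic alcohol while the tertiary alcohol is carried as its aluminium alkoxide.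

**Compound list**

1 | (E)-geranylacetone, (5E)-6,10-dimethylundeca-5,9-dien-2-one | CC(C)=CCC/C(C)=C/CCC(C)=O | starting material
2 | diethyl (5E)-6,10-dimethylundeca-1,5,9-trien-2-yl phosphate | CC(C)=CCC/C(C)=C/CCC(=C)OP(=O)(OCC)OCC | intermediate
3 | lithium (5E)-6,10-dimethylundeca-5,9-dien-1-yn-1-ide | CC(C)=CCC/C(C)=C/CCC#C[Li] | intermediate
4 | trimethyl[(6E)-7,11-dimethyldodeca-6,10-dien-2-yn-1-yl]silane | CC(C)=CCC/C(C)=C/CCC#CC[Si](C)(C)C | intermediate
5 | (3aS,5R,7aR)-5-bromo-1-ethenylidene-4,4,7a-trimethyloctahydro-1H-indene | C=C=C1[C@]2(C)CC[C@@H](Br)C(C)(C)[C@H]2CC1 | intermediate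
6 | (3aS,5R,7aR)-5-bromo-4,4,7a-trimethyloctahydro-1H-inden-1-one | O=C1[C@]2(C)CC[C@@H](Br)C(C)(C)[C@H]2CC1 | intermediate
7 | 5-(trimethylsilyl)pent-4-yn-1-ol | C[Si](C)(C)C#CCCCO | starting material
8 | 5-(trimethylsilyl)pent-4-ynal | C[Si](C)(C)C#CCCC=O | intermediate
9 | (5,5-dibromopent-1-yn-1-yl)trimethylsilane | C[Si](C)(C)C#CCCC(Br)Br | intermediate
10 | [1,1-dibromo-5-(trimethylsilyl)pent-4-yn-1-yl]lithium | [Li]C(Br)(Br)CCC#C[Si](C)(C)C | intermediate
11 | lithium alkoxide of (3aS,5R,7aR)-5-bromo-1-[1,1-dibromo-5-(trimethylsilyl)pent-4-yn-1-yl]-4,4,7a-trimethyloctahydro-1H-inden-1-ol (C1–O cis to the 7a-methyl) | [Li]O[C@@]1(C(Br)(Br)CCC#C[Si](C)(C)C)[C@]2(C)CC[C@@H](Br)C(C)(C)[C@H]2CC1 | intermediate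
12 | β-oxido carbenoid: alkoxide 11 with one bromine of the CBr2 group exchanged for lithium | [Li]O[C@@]1(C([Li])(Br)CCC#C[Si](C)(C)C)[C@]2(C)CC[C@@H](Br)C(C)(C)[C@H]2CC1 | intermediate
13 | lithium (4aS,6R,8aR)-6-bromo-5,5,8a-trimethyl-1-[4-(trimethylsilyl)but-3-yn-1-yl]-3,4,4a,5,6,7,8,8a-octahydronaphthalen-2-olate | [Li]OC1=C(CCC#C[Si](C)(C)C)[C@]2(C)CC[C@@H](Br)C(C)(C)[C@H]2CC1 | intermediate
14 | (1S,4aS,6R,8aR)-6-bromo-5,5,8a-trimethyl-1-[4-(trimethylsilyl)but-3-yn-1-yl]octahydronaphthalen-2(1H)-one | C[Si](C)(C)C#CCC[C@H]1[C@]2(C)CC[C@@H](Br)C(C)(C)[C@H]2CCC1=O | intermediate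
15 | (1S,4aS,6R,8aR)-6-bromo-1-(but-3-yn-1-yl)-5,5,8a-trimethyloctahydronaphthalen-2(1H)-one | C#CCC[C@H]1[C@]2(C)CC[C@@H](Br)C(C)(C)[C@H]2CCC1=O | intermediate
16 | (1R,4aS,6R,8aS)-6-bromo-1-(but-3-yn-1-yl)-5,5,8a-trimethyl-2-methylidenedecahydronaphthalene | C#CCC[C@H]1[C@]2(C)CC[C@@H](Br)C(C)(C)[C@H]2CCC1=C | intermediate
17 | (1S,2S,4aS,6R,8aR)-6-bromo-1-(but-3-yn-1-yl)-5,5,8a-trimethyloctahydro-1H-spiro[naphthalene-2,2′-oxirane] | C#CCC[C@H]1[C@]2(C)CC[C@@H](Br)C(C)(C)[C@H]2CC[C@@]13CO3 | intermediate
18 | (1S,2S,4aS,6R,8aR)-6-bromo-1-(but-3-yn-1-yl)-2,5,5,8a-tetramethyldecahydronaphthalen-2-ol | C#CCC[C@H]1[C@]2(C)CC[C@@H](Br)C(C)(C)[C@H]2CC[C@]1(C)O | intermediate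
19 | (E)-alkenyl(dimethyl)alane of 18 (methyl and aluminium cis on C13=C14; C8–O–AlMe2) | C/C(=C\[Al](C)C)CC[C@H]1[C@]2(C)CC[C@@H](Br)C(C)(C)[C@H]2CC[C@]1(C)O[Al](C)C | intermediate
20 | lithium butyl(dimethyl)alkenylalanate derived from 19 | [Li+].CCCC[Al-](C)(C)/C=C(\C)CC[C@H]1[C@]2(C)CC[C@@H](Br)C(C)(C)[C@H]2CC[C@]1(C)O[Al](C)C | intermediate
21 | (1S,2S,4aS,6R,8aR)-6-bromo-1-[(3E)-5-hydroxy-3-methylpent-3-en-1-yl]-2,5,5,8a-tetramethyldecahydronaphthalen-2-ol | C/C(=C\CO)CC[C@H]1[C@]2(C)CC[C@@H](Br)C(C)(C)[C@H]2CC[C@]1(C)O | target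

**Step count and risks**

Total step count: 11. Longest linear sequence: 9 steps (steps 1–3 and 6–11 from (E)-geranylacetone); steps 4 and 5 form a two-step side branch that joins at step 6.

The three steps most likely to fail:

Step 2. The face selection by the catalyst may be insufficient with a propargylsilane terminator. The cascade may also stop after ring A by proton loss, or the alkyne may be brominated competitively. Fallback, setting out from 4 and coming back at 6: cyclization of 4 with the achiral bromonium source Et2SBr·SbBrCl5 in MeNO2 at −25 °C should give 5 together with its mirror image (3aR,5S,7aS)-5-bromo-1-ethenylidene-4,4,7a-trimethyloctahydro-1H-indene F1. Ozonolysis as in step 3 should then give 6 together with its mirror image (3aR,5S,7aS)-5-bromo-4,4,7a-trimethyloctahydro-1H-inden-1-one F2. The two ketones are separated by preparative chromatography on a chiral stationary phase, and 6 re-enters at step 6, so that absolute configuration comes from resolution and not from catalysis.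

Step 6. Addition of the tertiary carbenoid 10 to the hindered ketone may be slow, so that enolization at C7 and carbenoid decomposition compete. In the 1,2-shift, migration of C7 may compete with migration of C10. Fallback, setting out from 6 (side chain from 7) and coming back at 14: alcohol 7 is converted with I2, PPh3 and imidazole into (5-iodopent-1-yn-1-yl)trimethylsilane F3, which is heated with PPh3 in MeCN to give triphenyl[5-(trimethylsilyl)pent-4-yn-1-yl]phosphonium iodide F4. Deprotonation of F4 with KN(SiMe3)2 gives triphenyl[5-(trimethylsilyl)pent-4-yn-1-ylidene]phosphorane F5. Wittig reaction of F5 with 6 in warm THF, which is well behaved for cyclopentanones next to a quaternary carbon, should give (3aS,5R,7aR)-5-bromo-4,4,7a-trimethyl-1-[(Z)-5-(trimethylsilyl)pent-4-yn-1-ylidene]octahydro-1H-indene F6. Oxidative ring expansion of this exocyclic alkene with PhI(OH)OTs in 95:5 MeOH/H2O should give 14: the iodane adds at C9, the solvent adds at C8, and C10 migrates to C9 with loss of iodobenzene.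

Step 9. Epoxidation may show poor facial selectivity at C8=C17, and the following hydride step may partly reduce the C3 bromide. Fallback, setting out from 16 and coming back at 18: Mukaiyama hydration of 16 with Mn(dpm)3 (tris(2,2,6,6-tetramethylheptane-3,5-dionato)manganese), PhSiH3 and O2 in iPrOH/CH2Cl2 at 0 °C, then P(OEt)3. Hydrogen-atom transfer to C17 gives the tertiary C8 radical, which should be trapped by O2 on the α-face, away from the C20 methyl. This gives 18 directly, without 17 and without LiAlH4; no new compound is made (F0).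

Further compounds
F1 | step 2 | (3aR,5S,7aS)-5-bromo-1-ethenylidene-4,4,7a-trimethyloctahydro-1H-indene | C=C=C1[C@@]2(C)CC[C@H](Br)C(C)(C)[C@@H]2CC1
F2 | step 2 | (3aR,5S,7aS)-5-bromo-4,4,7a-trimethyloctahydro-1H-inden-1-one | O=C1[C@@]2(C)CC[C@H](Br)C(C)(C)[C@@H]2CC1
F3 | step 6 | (5-iodopent-1-yn-1-yl)trimethylsilane | C[Si](C)(C)C#CCCCI
F4 | step 6 | triphenyl[5-(trimethylsilyl)pent-4-yn-1-yl]phosphonium iodide | C[Si](C)(C)C#CCCC[P+](c1ccccc1)(c1ccccc1)c1ccccc1.[I-]
F5 | step 6 | triphenyl[5-(trimethylsilyl)pent-4-yn-1-ylidene]phosphorane | C[Si](C)(C)C#CCCC=P(c1ccccc1)(c1ccccc1)c1ccccc1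
F6 | step 6 | (3aS,5R,7aR)-5-bromo-4,4,7a-trimethyl-1-[(Z)-5-(trimethylsilyl)pent-4-yn-1-ylidene]octahydro-1H-indene | C[Si](C)(C)C#CCC/C=C1\[C@]2(C)CC[C@@H](Br)C(C)(C)[C@H]2CC1
F0 | step 9 | none | none
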